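**Plan**

- Retrosynthetic cuts, in order: C9–C10 (enolate alkylation, closes the oxepane O/C5–C10 last); C8–O acyl (Mitsunobu); C7–C8 (indium Barbier with chloroacetaldehyde); C7=C11 and C6O–C12 (ring-closing metathesis, esterification); C3–C4 (7-exo Heck); C1–C2 (acetylide opening of a lactone); C10–O and C1–O (dioxanone from a diol); two C=C (Wittig on L-tartrate).
- Forward: L-tartrate acetonide → C2-symmetric divinyl diol → temporary 1,4-dioxan-2-one (one oxygen becomes the C5–O–C10 ether, the other is freed again as C6–OH) → oxepinone ring (O, C10, C1–C5) by Heck → butenolide by metathesis → trans lactone side chain by Barbier → oxepane by alkylation.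
- Stereochemistry: C5 and C6 are the two carbinol carbons of L-tartaric acid (its four carbons become C4–C7); C7 comes from anti attack on the butenolide; C8 from the chair Barbier adduct, inverted by Mitsunobu; C10 is set only in the last step.
- Feature used by the key step: in the oxepinone ring C10 is the only enolisable α-carbon of the C1 ketone (C2 is vinylic, C4 bears no hydrogen) and it sits across the ring oxygen from C5, so the C6–C7–C8–C9 chain on C5 can alkylate it on one face only; either C10 epimer of the precursor converges on 10S.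

Key step: step 12

Remark: atoms are numbered as in germacranolides (C1 ketone, C2=C3, C4=C15, C5 and C10 on the ether oxygen, C6 lactone carbinol, C8 ester carbinol, C11=C13, C12 lactone carbonyl, C14 methyl); the configuration at C10 before step 12 has no consequence and is drawn 10R, as SN2 inversion of 5 gives it; 9 and 10 are drawn open-chain although they equilibrate with six-membered lactols.

Step 1
Reactants: 1 dimethyl (4R,5R)-2,2-dimethyl-1,3-dioxolane-4,5-dicarboxylate
Product: 3 (4S,5S)-4,5-diethenyl-2,2-dimethyl-1,3-dioxolane, via dialdehyde 2 (not isolated)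
Conditions: i-Bu2AlH (2.1 equiv), toluene, −78 °C; then Ph3P=CH2 (from Ph3PCH3Br, KN(SiMe3)2), THF, −78 °C → rt
Reagents that add atoms: methyltriphenylphosphonium bromide, C[P+](c1ccccc1)(c1ccccc1)c1ccccc1.[Br-]
Why: Half-reduction of both esters gives the aluminium hemiacetals of dialdehyde 2, which should be trapped in the same flask by Wittig methylenation, so the epimerisable dialdehyde is never isolated and the two tartrate stereocentres (future C5 and C6) are carried over unchanged.

Step 2
Reactants: 3 (4S,5S)-4,5-diethenyl-2,2-dimethyl-1,3-dioxolane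
Product: 4 (3S,4S)-hexa-1,5-diene-3,4-diol
Conditions: 2 M aq. HCl, THF, 40 °C
Reagents that add atoms: none
Why: Acid-catalysed acetal hydrolysis should release the C2-symmetric diol without touching the two allylic stereocentres.

Step 3
Reactants: 4 (3S,4S)-hexa-1,5-diene-3,4-diol; 5 (2S)-2-chloropropanoyl chloride
Product: 7 (3R,5S,6S)-5,6-diethenyl-3-methyl-1,4-dioxan-2-one, via chloro ester 6 (not isolated)
Conditions: 5 (1.0 equiv), pyridine, CH2Cl2, −78 → 0 °C; then NaH, Bu4NI (cat.), THF, 0 °C → rt
Reagents that add atoms: none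
Why: O-Acylation of either of the two homotopic hydroxyls gives the same ester, and intramolecular Williamson etherification (6-exo-tet SN2 with inversion at the chloride carbon) should then close a temporary 1,4-dioxan-2-one in which one tartrate oxygen has become the C5–O–C10 ether and the other an ester oxygen.

Step 4
Reactants: 7 (3R,5S,6S)-5,6-diethenyl-3-methyl-1,4-dioxan-2-one; 8 ethynylmagnesium bromide
Product: 9 (4R)-4-{[(3S,4S)-4-hydroxyhexa-1,5-dien-3-yl]oxy}pent-1-yn-3-one
Conditions: 8 (1.15 equiv), THF, −78 °C; AcOH quench at −78 °C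
Reagents that add atoms: none
Why: Acylation of the alkynyl Grignard reagent by the lactone should stop at the ketone level because the tetrahedral magnesium lactolate survives at −78 °C, and protonation opens the temporary ring to the ynone with C6–OH free.

Step 5
Reactants: 9 (4R)-4-{[(3S,4S)-4-hydroxyhexa-1,5-dien-3-yl]oxy}pent-1-yn-3-one
Product: 10 (1Z,4R)-4-{[(3S,4S)-4-hydroxyhexa-1,5-dien-3-yl]oxy}-1-iodopent-1-en-3-one
Conditions: NaI (1.5 equiv), AcOH, rt, dark
Reagents that add atoms: sodium iodide, [Na+].[I-]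
Why: Conjugate hydroiodination of the ynone is an anti addition, so the kinetic product should be the (Z)-β-iodoenone with iodine cis to the carbonyl, the geometry the seven-membered ring needs.

Step 6
Reactants: 10 (1Z,4R)-4-{[(3S,4S)-4-hydroxyhexa-1,5-dien-3-yl]oxy}-1-iodopent-1-en-3-one
Product: 11 (2R,7S)-7-[(1S)-1-hydroxyprop-2-en-1-yl]-2-methyl-6-methylidene-6,7-dihydrooxepin-3(2H)-one
Conditions: Pd(OAc)2 (10 mol %), PPh3 (25 mol %), Ag2CO3 (1.5 equiv), MeCN (0.01 M), 70 °C
Reagents that add atoms: none
Why: Intramolecular Heck reaction, in which oxidative addition of zerovalent palladium into the vinyl C–I bond, 7-exo-trig insertion of the C4=C15 vinyl group and β-hydride elimination of the only β-hydrogen (on C4) should give the ring dienone with its exocyclic methylene, while Ag2CO3 takes iodide and hydride off palladium before the diene can migrate; no stereocentre is formed.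

Step 7
Reactants: 11 (2R,7S)-7-[(1S)-1-hydroxyprop-2-en-1-yl]-2-methyl-6-methylidene-6,7-dihydrooxepin-3(2H)-one; 12 2-(bromomethyl)prop-2-enoic acid
Product: 13 (1S)-1-[(2S,7R)-7-methyl-3-methylidene-6-oxo-2,3,6,7-tetrahydrooxepin-2-yl]prop-2-en-1-yl 2-(bromomethyl)prop-2-enoate
Conditions: DCC, DMAP (5 mol %), CH2Cl2, 0 °C
Reagents that add atoms: none
Why: Steglich esterification of the C6 alcohol with retention should install C11, C12 and C13 of the lactone together with the allylic bromide needed in step 9.

Step 8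
Reactants: 13 (1S)-1-[(2S,7R)-7-methyl-3-methylidene-6-oxo-2,3,6,7-tetrahydrooxepin-2-yl]prop-2-en-1-yl 2-(bromomethyl)prop-2-enoate
Product: 14 (5S)-3-(bromomethyl)-5-[(2S,7R)-7-methyl-3-methylidene-6-oxo-2,3,6,7-tetrahydrooxepin-2-yl]furan-2(5H)-one
Conditions: second-generation Grubbs catalyst (10 mol %), toluene (0.005 M), 80 °C
Reagents that add atoms: none
Why: Ring-closing metathesis between the C7 vinyl group and the acrylate methylene should give the butenolide, the only ring of reasonable size open to the ruthenium carbene because the other alkenes are the ring enone and a 1,1-disubstituted diene terminus.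

Step 9
Reactants: 14 (5S)-3-(bromomethyl)-5-[(2S,7R)-7-methyl-3-methylidene-6-oxo-2,3,6,7-tetrahydrooxepin-2-yl]furan-2(5H)-one; 15 chloroacetaldehyde
Product: 16 (4R,5S)-4-[(1R)-2-chloro-1-hydroxyethyl]-3-methylidene-5-[(2S,7R)-7-methyl-3-methylidene-6-oxo-2,3,6,7-tetrahydrooxepin-2-yl]oxolan-2-one
Conditions: In powder (1.5 equiv), 15 (50 wt % in H2O, 4 equiv), THF–H2O 1:1, rt
Reagents that add atoms: none
Why: Indium-mediated Barbier allylation, in which the allylindium attacks the aldehyde through C7 and shifts the double bond to the exocyclic C11=C13 position; approach anti to the oxepinone on C6 should set C7 trans, the chair Zimmerman–Traxler arrangement with CH2Cl equatorial should set C8 as the 7,8-anti (8R) carbinol, and the aldehyde should outrun the hindered conjugated ketone.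

Step 10
Reactants: 16 (4R,5S)-4-[(1R)-2-chloro-1-hydroxyethyl]-3-methylidene-5-[(2S,7R)-7-methyl-3-methylidene-6-oxo-2,3,6,7-tetrahydrooxepin-2-yl]oxolan-2-one; 17 angelic acid
Product: 18 (1S)-2-chloro-1-{(2S,3S)-4-methylidene-2-[(2S,7R)-7-methyl-3-methylidene-6-oxo-2,3,6,7-tetrahydrooxepin-2-yl]-5-oxooxolan-3-yl}ethyl (2Z)-2-methylbut-2-enoate
Conditions: 17 (2 equiv), PPh3 (2 equiv), DIAD (2 equiv), toluene, 0 °C → rt
Reagents that add atoms: none
Why: Mitsunobu esterification with SN2 inversion should turn the 8R carbinol into the angelate with the spatial arrangement at C8 of the target, under neutral conditions that spare the Z geometry of the acid.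

Step 11
Reactants: 18 (1S)-2-chloro-1-{(2S,3S)-4-methylidene-2-[(2S,7R)-7-methyl-3-methylidene-6-oxo-2,3,6,7-tetrahydrooxepin-2-yl]-5-oxooxolan-3-yl}ethyl (2Z)-2-methylbut-2-enoate
Product: 19 (1S)-2-iodo-1-{(2S,3S)-4-methylidene-2-[(2S,7R)-7-methyl-3-methylidene-6-oxo-2,3,6,7-tetrahydrooxepin-2-yl]-5-oxooxolan-3-yl}ethyl (2Z)-2-methylbut-2-enoate
Conditions: NaI (10 equiv), butan-2-one, 65 °C, dark
Reagents that add atoms: sodium iodide, [Na+].[I-]
Why: Finkelstein halide exchange at the primary carbon (SN2, driven by precipitation of NaCl) should give the iodide needed for a fast ring closure without touching a stereocentre.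

Step 12
Reactants: 19 (1S)-2-iodo-1-{(2S,3S)-4-methylidene-2-[(2S,7R)-7-methyl-3-methylidene-6-oxo-2,3,6,7-tetrahydrooxepin-2-yl]-5-oxooxolan-3-yl}ethyl (2Z)-2-methylbut-2-enoate
Product: 21 CNP0282559.1, via potassium enolate 20 (not isolated)
Conditions: KN(SiMe3)2 (1.05 equiv), THF (0.002 M), −78 °C → 0 °C
Reagents that add atoms: none
Why: KN(SiMe3)2 should remove the only enolisable α-hydrogen of the C1 ketone (C10–H), and C10 of enolate 20 then displaces iodide at C9 in an intramolecular SN2 alkylation of a ketone enolate, the classical way to close a bridged ring onto a quaternary carbon. The oxepane (O, C5, C6, C7, C8, C9, C10) closes in the 7-exo-tet mode. The enolate is planar, so the configuration at C10 of 19 is erased, and the C9–C10 bond can form only on the ring face that carries the C5 side chain, which makes the step stereoconvergent and should deliver 10S. The selectivity needed is C-alkylation at C9 over conjugate addition, acyl transfer and elimination: C13 of the methylene lactone is held away from C10 (torsion C6–C7–C11=C13 near 180°), attack on the lactone or angelate carbonyl is reversible because no acidic hydrogen would remain, and high dilution suppresses intermolecular Michael addition. A [2,3]-Wittig shift through the allylic C5–O bond should be blocked because its transition state would put sp2 carbons (C10 and C4) at both bridgeheads of a bicyclo[3.2.1] frame.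

**Compound list**

1 | dimethyl (4R,5R)-2,2-dimethyl-1,3-dioxolane-4,5-dicarboxylate (dimethyl 2,3-O-isopropylidene-L-tartrate) | COC(=O)[C@@H]1OC(C)(C)O[C@H]1C(=O)OC | starting material
2 | (4R,5R)-2,2-dimethyl-1,3-dioxolane-4,5-dicarbaldehyde (formed as its aluminium hemiacetal) | O=C[C@@H]1OC(C)(C)O[C@H]1C=O | intermediate
3 | (4S,5S)-4,5-diethenyl-2,2-dimethyl-1,3-dioxolane | C=C[C@@H]1OC(C)(C)O[C@H]1C=C | intermediate
4 | (3S,4S)-hexa-1,5-diene-3,4-diol | C=C[C@H](O)[C@@H](O)C=C | intermediate
5 | (2S)-2-chloropropanoyl chloride | C[C@H](Cl)C(Cl)=O | starting material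
6 | (3S,4S)-4-hydroxyhexa-1,5-dien-3-yl (2S)-2-chloropropanoate | C=C[C@H](O)[C@@H](OC(=O)[C@H](C)Cl)C=C | intermediate
7 | (3R,5S,6S)-5,6-diethenyl-3-methyl-1,4-dioxan-2-one | C=C[C@@H]1OC(=O)[C@@H](C)O[C@H]1C=C | intermediate
8 | ethynylmagnesium bromide | C#C[Mg]Br | starting material
9 | (4R)-4-{[(3S,4S)-4-hydroxyhexa-1,5-dien-3-yl]oxy}pent-1-yn-3-one | C=C[C@H](O)[C@H](C=C)O[C@H](C)C(=O)C#C | intermediate
10 | (1Z,4R)-4-{[(3S,4S)-4-hydroxyhexa-1,5-dien-3-yl]oxy}-1-iodopent-1-en-3-one | C=C[C@H](O)[C@H](C=C)O[C@H](C)C(=O)/C=C\I | intermediate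
11 | (2R,7S)-7-[(1S)-1-hydroxyprop-2-en-1-yl]-2-methyl-6-methylidene-6,7-dihydrooxepin-3(2H)-one | C=C[C@H](O)[C@H]1O[C@H](C)C(=O)C=CC1=C | intermediate
12 | 2-(bromomethyl)prop-2-enoic acid | C=C(CBr)C(=O)O | starting material
13 | (1S)-1-[(2S,7R)-7-methyl-3-methylidene-6-oxo-2,3,6,7-tetrahydrooxepin-2-yl]prop-2-en-1-yl 2-(bromomethyl)prop-2-enoate | C=C[C@H](OC(=O)C(=C)CBr)[C@H]1O[C@H](C)C(=O)C=CC1=C | intermediate
14 | (5S)-3-(bromomethyl)-5-[(2S,7R)-7-methyl-3-methylidene-6-oxo-2,3,6,7-tetrahydrooxepin-2-yl]furan-2(5H)-one | O=C1O[C@@H](C=C1CBr)[C@H]1O[C@H](C)C(=O)C=CC1=C | intermediate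
15 | chloroacetaldehyde | O=CCCl | starting material
16 | (4R,5S)-4-[(1R)-2-chloro-1-hydroxyethyl]-3-methylidene-5-[(2S,7R)-7-methyl-3-methylidene-6-oxo-2,3,6,7-tetrahydrooxepin-2-yl]oxolan-2-one | C=C1C(=O)O[C@@H]([C@H]1[C@@H](O)CCl)[C@H]1O[C@H](C)C(=O)C=CC1=C | intermediate
17 | angelic acid, (2Z)-2-methylbut-2-enoic acid | C/C=C(C)\C(=O)O | starting material
18 | (1S)-2-chloro-1-{(2S,3S)-4-methylidene-2-[(2S,7R)-7-methyl-3-methylidene-6-oxo-2,3,6,7-tetrahydrooxepin-2-yl]-5-oxooxolan-3-yl}ethyl (2Z)-2-methylbut-2-enoate | C=C1C(=O)O[C@@H]([C@H]1[C@H](OC(=O)/C(C)=C\C)CCl)[C@H]1O[C@H](C)C(=O)C=CC1=C | intermediate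
19 | (1S)-2-iodo-1-{(2S,3S)-4-methylidene-2-[(2S,7R)-7-methyl-3-methylidene-6-oxo-2,3,6,7-tetrahydrooxepin-2-yl]-5-oxooxolan-3-yl}ethyl (2Z)-2-methylbut-2-enoate | C=C1C(=O)O[C@@H]([C@H]1[C@H](OC(=O)/C(C)=C\C)CI)[C@H]1O[C@H](C)C(=O)C=CC1=C | intermediate
20 | potassium enolate of 19 (C1 oxygen, C1=C10 double bond) | C=C1C(=O)O[C@@H]([C@H]1[C@H](OC(=O)/C(C)=C\C)CI)[C@H]1OC(C)=C([O-])C=CC1=C.[K+] | intermediate
21 | CNP0282559.1, (5S,6S,7R,8R,10S)-5,10-epoxy-1-oxogermacra-2,4(15),11(13)-trien-12,6-olid-8-yl (2Z)-2-methylbut-2-enoate | C=C1C(=O)O[C@H]2[C@H]1[C@H](OC(=O)/C(C)=C\C)C[C@]1(C)O[C@H]2C(=C)C=CC1=O | target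

Total step count: 12. Longest linear sequence: 12 steps (1 → 21); 5, 8, 12, 15 and 17 are bought.

**Steps most likely to fail**

Step 12. C-Alkylation at the fully substituted enolate carbon may be slow, so that intermolecular conjugate addition of the enolate to the methylene lactone or dienone of a second molecule, loss of HI, and γ-deprotonation of the angelate with Z to E scrambling take over. The fallback sets out from 16 and comes back at 21. Compound 16 is silylated (Et3SiOTf, 2,6-lutidine) to the triethylsilyl ether of 16 F1, and chloride is exchanged for iodide (NaI, butan-2-one) to give the iodide of the silyl ether F2. F2 carries no ester at C8 and is cyclised with KN(SiMe3)2 at the same dilution to the bicyclic 8-epi silyl ether F3. HF·pyridine frees the bicyclic 8-epi alcohol F4, and Mitsunobu esterification with 17 (PPh3, DIAD), whose carboxylate enters on the ring face turned away from the C1–C4 bridge, should give 21.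

Step 6. Ring–chain tautomerism of 10 to its six-membered lactol may withdraw the iodoenone from the cyclisation, and palladium hydride may re-add and move the exocyclic double bond into conjugation with the ring oxygen. The fallback sets out from 7 and comes back at 11. Lactone 7 is opened with Me(MeO)NH·HCl and AlMe3 to the hydroxy Weinreb amide F5, and its hydroxyl is capped (t-BuMe2SiOTf, 2,6-lutidine) to give the silylated Weinreb amide F6. Reagent 8 converts F6 into the silylated ynone F7, and NaI in AcOH gives the silylated (Z)-iodoenone F8, which can no longer form a lactol. F8 is cyclised under the Heck conditions of step 6 to the silyl ether of 11 F9, and HF·pyridine returns 11.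

Step 10. The activated C8 oxygen may be lost by E2 elimination toward the allylic C7–H, or the phosphine may add reversibly to the unsaturated acid and scramble Z to E. The fallback sets out from 16 and comes back at 18. Compound 16 is converted (Tf2O, 2,6-lutidine, CH2Cl2, −78 °C) into the trifluoromethanesulfonate of 16 F10, which is displaced with inversion by cesium angelate (17, Cs2CO3, 18-crown-6, toluene), a phosphine-free SN2 esterification that returns 18.

Further compounds
F1 | step 12 | O-triethylsilyl ether of 16 | C=C1C(=O)O[C@@H]([C@H]1[C@@H](O[Si](CC)(CC)CC)CCl)[C@H]1O[C@H](C)C(=O)C=CC1=C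
F2 | step 12 | iodide of the silyl ether (F1 with I in place of Cl) | C=C1C(=O)O[C@@H]([C@H]1[C@@H](O[Si](CC)(CC)CC)CI)[C@H]1O[C@H](C)C(=O)C=CC1=C
F3 | step 12 | bicyclic 8-epi triethylsilyl ether (21 with inverted C8 carrying OSiEt3 in place of the angelate) | C=C1C(=O)O[C@H]2[C@H]1[C@@H](O[Si](CC)(CC)CC)C[C@]1(C)O[C@H]2C(=C)C=CC1=O
F4 | step 12 | bicyclic 8-epi alcohol (21 with inverted C8 carrying OH in place of the angelate) | C=C1C(=O)O[C@H]2[C@H]1[C@@H](O)C[C@]1(C)O[C@H]2C(=C)C=CC1=O
F5 | step 6 | (2R)-2-{[(3S,4S)-4-hydroxyhexa-1,5-dien-3-yl]oxy}-N-methoxy-N-methylpropanamide | C=C[C@H](O)[C@H](C=C)O[C@H](C)C(=O)N(C)OC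
F6 | step 6 | tert-butyldimethylsilyl ether of F5 | C=C[C@H](O[Si](C)(C)C(C)(C)C)[C@H](C=C)O[C@H](C)C(=O)N(C)OC
F7 | step 6 | tert-butyldimethylsilyl ether of 9 | C=C[C@H](O[Si](C)(C)C(C)(C)C)[C@H](C=C)O[C@H](C)C(=O)C#C
F8 | step 6 | tert-butyldimethylsilyl ether of 10 | C=C[C@H](O[Si](C)(C)C(C)(C)C)[C@H](C=C)O[C@H](C)C(=O)/C=C\I
F9 | step 6 | tert-butyldimethylsilyl ether of 11 | C=C[C@H](O[Si](C)(C)C(C)(C)C)[C@H]1O[C@H](C)C(=O)C=CC1=C
F10 | step 10 | trifluoromethanesulfonate of 16 | C=C1C(=O)O[C@@H]([C@H]1[C@@H](OS(=O)(=O)C(F)(F)F)CCl)[C@H]1O[C@H](C)C(=O)C=CC1=C
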